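Do birch and elm differ by more than the margin in target after 6.0 d, and if so, which holds more?

| flask | starting material | reagent | free catalyst | second catalyst | temperature | remark | time |
|---|---|---|---|---|---|---|---|
| theta | 15 mM | 3 equiv | 7.9 mol% | 5 mol% | 20 °C | run made earlier |  |
| eta | 15 mM | 3 equiv | 10 mol% | 5 mol% | 31 °C | run made earlier |  |
| delta | 15 mM | 3 equiv | 17 mol% | 5 mol% | 20 °C | run made earlier |  |
| gamma | 15 mM | 3 equiv | 15 mol% | 6.6 mol% | 31 °C | run made earlier |  |
| birch | 15 mM | 3.00 equiv | 15 mol% | 5 mol% | 25 °C |  | 6.0 d |
| elm | 10 mM | 3.00 equiv | 8 mol% | 8 mol% | 25 °C |  | 6.0 d |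

- theta (time / d: target / %): 1.25: 41.1; 2.50: 48.1; 4.00: 50.1; 5.00: 51.1; 6.00: 49.7
- eta (time / d: target / %): 0.500: 40.3; 1.67: 44.3; 3.00: 44.8; 4.00: 46.1; 6.00: 47.9
- delta (time / d: target / %): 0.500: 34.8; 0.833: 45.4; 1.67: 53.0; 3.00: 51.9; 6.00: 49.5
- gamma (time / d: target / %): 1.25: 46.3; 2.50: 43.6; 4.00: 44.3; 5.00: 43.2; 6.00: 43.9

(readings scatter by 1 percentage point)

- for target the idle complex is counted in
- on the list of suspects stand: starting material + free catalyst -> free catalyst + open intermediate; second catalyst + open intermediate <-> catalyst intermediate; reagent + catalyst intermediate -> second catalyst + target; free catalyst + target -> spent catalyst; target + free catalyst <-> isomer of the product + free catalyst; free catalyst + target <-> idle complex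
- where the amount of starting material changes, what is given in equivalents or mol% on it follows

- which of the two ends with the higher amount of target, in percent of the starting material charged ("neither" if they lie within 2 percentage points) (birch / elm / neither)
- target at the end, in percent of the starting material charged, birch
- target at the end, in percent of the starting material charged, elm

I worked with the fraction left, taking the gap between target and its plateau as a pseudo-first-order decay whose half-time goes as one over [free catalyst]. In the delta run, 34.3 % of the gap stood at 0.500 d, which gives 0.324 d at 20 °C. In the eta run, 10.0 % stood at 0.500 d, which gives 0.151 d at 31 °C. Scaling both to elm's [free catalyst] and taking their geometric middle for 25 °C gave 0.541 d. This is elm's opening half-time, the time in which the fraction of starting material left halves at the charged [free catalyst]. For birch it comes to 0.192 d. Since 6.0 d is far longer than either, I put both flasks on a plateau between the last theta reading, 49.7 %, and the last gamma reading, 43.9 %.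

The forecast said neither, with birch at 47 % (44 % to 50 %) and elm at 48.5 % (43 % to 52 %), and it spoke of “a target/isomer equilibrium that slightly disfavours the target when warmer”.

The flasks gave 47.5 % for birch and 47.9 % for elm, so the answer is neither.

    starting material + free catalyst → free catalyst + open intermediate (k = 0.864 M⁻¹ min⁻¹, Ea = 48.0 kJ mol⁻¹)
    second catalyst + open intermediate ⇌ catalyst intermediate (K = 348 M⁻¹, k = 9.62 M⁻¹ min⁻¹, Ea = 62.0 kJ mol⁻¹, ΔH = −33.0 kJ mol⁻¹)
    reagent + catalyst intermediate → second catalyst + target (k = 4.57 M⁻¹ min⁻¹, Ea = 69.0 kJ mol⁻¹)
    free catalyst + target → spent catalyst (k = 0.0900 M⁻¹ min⁻¹, Ea = 60.0 kJ mol⁻¹)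
    target + free catalyst ⇌ isomer of the product + free catalyst, rate k5*[free catalyst]*[target] forward; the back reaction follows from the equilibrium constant (K = 0.750, k = 1.18 M⁻¹ min⁻¹, Ea = 50.0 kJ mol⁻¹, ΔH = 20.0 kJ mol⁻¹)
    free catalyst + target ⇌ idle complex (K = 48.6 M⁻¹, k = 1.67 M⁻¹ min⁻¹, Ea = 57.0 kJ mol⁻¹, ΔH = −34.0 kJ mol⁻¹)
    (constants at 25 °C)

At 0.638 d in elm, free target went into isomer of the product 13 times as fast as into spent catalyst, forward steps alone, while it was made 2.39 times faster than it was used up. The opening half-time put 0.0459 % of the starting material left in elm, but 12 % stood there, with free catalyst at 5.69 % of its charge. In a neighbour of elm charged with 2.5 mM of starting material at the same loadings, the charged [free catalyst] is a quarter of elm's, so the opening half-time comes to 2.16 d and puts 14.6 % left; 29 % stood there, with free catalyst at 58.4 % of its charge.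

The earlier runs and the new flask come from a simulation with constants of no real substance, noise included.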